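**Plan**

1. Retrosynthesis: the two O-benzyl ethers are cut first, then the bond between the 3,4-dimethoxybenzyl CH2 and lactone C4, then the bond between lactone C3 and the catechol benzyl CH2. What is left is (R)-paraconic acid, whose carboxyl group sits on the ring carbon that becomes C4.
2. Forward: the oxolan-2-one ring is bought ready-made. The catechol arm is joined at C3 by dianion alkylation, the acid is made a redox-active ester, the 3,4-dimethoxybenzyl arm is joined at C4 by nickel-catalysed decarboxylative coupling with a benzylic zinc chloride, and hydrogenolysis frees the catechol.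
3. Enabling feature: C4 of the oxolan-2-one ring is a secondary sp3 carbon that is the carboxyl-bearing carbon of paraconic acid and is flanked by the C3 stereocentre in a five-membered ring. Its planar radical, set free by loss of CO2, is captured on the face anti to the C3 substituent.
4. Stereochemistry: a relay. The C4 carboxyl group of (R)-paraconic acid steers the C3 alkylation trans (3R); it then leaves as CO2 and the C3 arm steers the new C4–CH2 bond trans (4R).
5. Helper groups: the carboxyl group as its phthalimide ester (leaves in the key step) and two benzyl ethers (leave in the last step).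

Key step: step 4

Assumption: (R)-paraconic acid 1 is taken as a purchasable single enantiomer (the acid is also resolved from the racemate through amine salts); ring positions in the text follow the numbering of the target lactone, C3 carrying the catechol arm and C4 the 3,4-dimethoxybenzyl arm, whatever the locants in the names of intermediates.

**Route**

Step 1
Reactants: 1 (R)-paraconic acid [(3R)-5-oxooxolane-3-carboxylic acid]; 2 3,4-bis(benzyloxy)benzyl chloride
Product: 4 (3R,4R)-4-[3,4-bis(benzyloxy)benzyl]-5-oxooxolane-3-carboxylic acid (trans), via disodium enolate carboxylate 3 (not isolated)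
Conditions: NaN(SiMe3)2 (2.3 equiv), THF, −78 °C; then 2, Bu4NI (cat.), −78 → −30 °C; aq. HCl work-up
Reagents that add atoms: none
Why: Alkylation of a lactone enolate held in a carboxylate dianion (the way 3-alkylparaconic acids are made): the second equivalent of base removes the proton alpha to the lactone carbonyl, and the benzylic halide should enter C3 on the ring face opposite to the neighbouring carboxylate, which sets 3R trans to the carboxyl group.

Step 2
Reactants: 4 (3R,4R)-4-[3,4-bis(benzyloxy)benzyl]-5-oxooxolane-3-carboxylic acid
Product: 5 1,3-dioxoisoindolin-2-yl (3R,4R)-4-[3,4-bis(benzyloxy)benzyl]-5-oxooxolane-3-carboxylate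
Conditions: N-hydroxyphthalimide, iPrN=C=NiPr, DMAP (cat.), CH2Cl2, 0 °C → rt
Reagents that add atoms: N-hydroxyphthalimide, O=C1c2ccccc2C(=O)N1O
Why: Carbodiimide (Steglich-type) esterification with N-hydroxyphthalimide should give the redox-active ester; no stereocentre is formed, and the configuration of the carboxyl-bearing carbon is of no consequence because it is erased in step 4.

Step 3
Reactants: 6 3,4-dimethoxybenzyl chloride
Product: 7 (3,4-dimethoxybenzyl)zinc chloride (THF solution, LiCl complex)
Conditions: Zn dust (activated with BrCH2CH2Br, Me3SiCl), LiCl, THF, 25 °C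
Reagents that add atoms: zinc, [Zn]
Why: LiCl-promoted direct insertion of zinc into a benzylic C–Cl bond should give the benzylic zinc chloride with little Wurtz coupling and without harm to the aryl methyl ethers.

Step 4
Reactants: 5 1,3-dioxoisoindolin-2-yl (3R,4R)-4-[3,4-bis(benzyloxy)benzyl]-5-oxooxolane-3-carboxylate; 7 (3,4-dimethoxybenzyl)zinc chloride
Product: 8 (3R,4R)-3-[3,4-bis(benzyloxy)benzyl]-4-(3,4-dimethoxybenzyl)oxolan-2-one
Conditions: NiCl2·glyme (20 mol%), 4,4′-di-tert-butyl-2,2′-bipyridine (40 mol%), 7 (2.5 equiv), THF/DMF, 25 °C
Reagents that add atoms: none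
Why: Proposed new method: transmetalation of 7 to the bipyridine nickel catalyst should give a benzyl complex of monovalent nickel that transfers one electron to the N-acyloxyphthalimide of 5, which loses phthalimide anion and CO2 and leaves a planar secondary radical at lactone C4; the radical is caught by the benzyl complex of divalent nickel formed alongside, and the trivalent nickel species that results makes the CH2–C4 bond by reductive elimination. The closest known reaction type is the nickel-catalysed decarboxylative Negishi alkyl–alkyl coupling of N-hydroxyphthalimide esters of secondary acids with primary alkylzinc reagents; new here are a benzylic zinc chloride as the nucleophile and a radical on a lactone ring, argued for by the ready transmetalation of benzylic zinc halides to nickel and by the inertness of lactones and aryl ethers toward organozinc chlorides at room temperature. No ring is closed. The one new stereocentre, C4, is under substrate control: in the five-membered ring the nickel complex meets the radical on the face opposite to the C3 arylmethyl group, so the 3,4-trans (3R,4R) lactone should result, and reductive elimination keeps that geometry. The step needs cross-coupling to outrun homocoupling of the benzyl partner and radical capture to outrun beta-hydride loss and hydrogen abstraction, which an excess of 7 and the chelating bipyridine ligand serve; cyclisation of the radical onto the neighbouring arene is not to be feared because it would be a 5-endo closure. C3 keeps its configuration because the medium holds no base strong enough to enolise the lactone.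

Step 5
Reactants: 8 (3R,4R)-3-[3,4-bis(benzyloxy)benzyl]-4-(3,4-dimethoxybenzyl)oxolan-2-one
Product: 9 3'-O-demethylarctigenin [(3R,4R)-3-(3,4-dihydroxybenzyl)-4-(3,4-dimethoxybenzyl)oxolan-2-one]
Conditions: H2 (1 atm), Pd/C, EtOAc/MeOH, rt
Reagents that add atoms: none
Why: Hydrogenolysis of the two aryl benzyl ethers over palladium should free the catechol, while the methyl ethers, the lactone and both stereocentres are inert under these neutral conditions.

**Compound list**

1 | (R)-paraconic acid, (3R)-5-oxooxolane-3-carboxylic acid | OC(=O)[C@H]1COC(=O)C1 | starting material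
2 | 3,4-bis(benzyloxy)benzyl chloride | ClCc1ccc(OCc2ccccc2)c(OCc2ccccc2)c1 | starting material
3 | disodium (3R)-5-oxido-2,3-dihydrofuran-3-carboxylate (enolate carboxylate dianion of 1) | [Na+].[Na+].[O-]C(=O)[C@H]1COC([O-])=C1 | intermediate
4 | (3R,4R)-4-[3,4-bis(benzyloxy)benzyl]-5-oxooxolane-3-carboxylic acid | OC(=O)[C@H]1COC(=O)[C@@H]1Cc1ccc(OCc2ccccc2)c(OCc2ccccc2)c1 | intermediate
5 | 1,3-dioxoisoindolin-2-yl (3R,4R)-4-[3,4-bis(benzyloxy)benzyl]-5-oxooxolane-3-carboxylate | O=C(ON1C(=O)c2ccccc2C1=O)[C@H]1COC(=O)[C@@H]1Cc1ccc(OCc2ccccc2)c(OCc2ccccc2)c1 | intermediate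
6 | 3,4-dimethoxybenzyl chloride | COc1ccc(CCl)cc1OC | starting material
7 | (3,4-dimethoxybenzyl)zinc chloride | COc1ccc(C[Zn]Cl)cc1OC | intermediate
8 | (3R,4R)-3-[3,4-bis(benzyloxy)benzyl]-4-(3,4-dimethoxybenzyl)oxolan-2-one | COc1ccc(C[C@H]2COC(=O)[C@@H]2Cc2ccc(OCc3ccccc3)c(OCc3ccccc3)c2)cc1OC | intermediate
9 | 3'-O-demethylarctigenin, (3R,4R)-3-(3,4-dihydroxybenzyl)-4-(3,4-dimethoxybenzyl)oxolan-2-one | COc1ccc(C[C@H]2COC(=O)[C@@H]2Cc2ccc(O)c(O)c2)cc1OC | target

**Count**

Total steps: 5. Longest linear sequence: 4 steps (1, 2, 4, 5) from (R)-paraconic acid; step 3 makes the coupling partner.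

**Steps most likely to fail**

Step 4 (proposed new method).
- What may go wrong: homocoupling of the benzyl partner at nickel; loss of the C4 radical by beta-hydride elimination or hydrogen abstraction; incomplete facial selectivity at C4. A cis isomer would have to be removed by chromatography and not by base, since epimerisation at C3 would lead into the enantiomeric series.
- Fallback by known chemistry, from 4 to 9: the acid 4 is condensed with ethanethiol (EDC, DMAP, CH2Cl2) to the S-ethyl thioester F1. Liebeskind–Srogl coupling with 3,4-dimethoxyphenylboronic acid (Pd2(dba)3, tri(2-furyl)phosphine, copper thiophene-2-carboxylate CuO2CC4H3S, THF, 50 °C) gives the aryl ketone F2. The carboxyl carbon is kept there as the future benzylic carbon, and C4, now alpha to the ketone, can only settle in the trans arrangement. Hydrogenation (H2, Pd/C, AcOH, cat. HClO4) then reduces the electron-rich aryl ketone to CH2 and cleaves both benzyl ethers, giving 9 directly.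

Step 1.
- What may go wrong: deprotonation next to the carboxylate with beta-elimination and opening of the lactone; O-alkylation of the carboxylate; incomplete trans selectivity, which after step 4 would show up as loss of enantiomeric purity (4 is therefore to be brought to diastereomeric purity before step 2).
- Fallback, from 2 to 4, which replaces the relay from paraconic acid by auxiliary control and makes the route independent of enantiopure 1:
  - Purchased 4-tert-butoxy-4-oxobutanoic acid and (R)-4-benzyl-1,3-oxazolidin-2-one are joined through the pivaloyl mixed anhydride (tBuCOCl, Et3N, LiCl, THF) to the imide F3.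
  - Its sodium enolate (NaN(SiMe3)2, THF, −78 °C) is alkylated with 2 (Bu4NI) on the face away from the benzyl group of the auxiliary (Evans alkylation) to the alkylated imide F4, which carries the required R centre.
  - LiOH/H2O2 removes the auxiliary and gives the acid F5.
  - Its dianion (LiN(iPr)2, 2.2 equiv, THF, −78 °C) forms next to the tert-butyl ester and is hydroxymethylated with monomeric formaldehyde to the hydroxy acid F6, as both epimers at the new centre.
  - CF3CO2H closes the gamma-lactone and cleaves the tert-butyl ester to give 4, which is separated from its epimer, the cis acid F7.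

Step 2.
- What may go wrong: base-induced beta-elimination of the activated ester with opening of the lactone, or hydrolysis of the ester during purification.
- Fallback, from 4 to 8, which avoids any activated ester: the free acid 4 is coupled with the benzyl chloride 6 under photoredox/nickel dual catalysis (Ir[dF(CF3)ppy]2(dtbbpy)PF6, NiCl2·glyme, 4,4′-dimethoxy-2,2′-bipyridine, K2CO3, MeCN/H2O, blue light). Photo-oxidation of the carboxylate sets free the same C4 radical, which low-valent nickel joins to the benzyl group to give 8. This is a known reaction type, though less developed for acids without a heteroatom next to the carboxyl group, and it makes no compound outside the list.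

**Further compounds**

F1 | step 4 | S-ethyl (3R,4R)-4-[3,4-bis(benzyloxy)benzyl]-5-oxooxolane-3-carbothioate | CCSC(=O)[C@H]1COC(=O)[C@@H]1Cc1ccc(OCc2ccccc2)c(OCc2ccccc2)c1
F2 | step 4 | (3R,4R)-3-[3,4-bis(benzyloxy)benzyl]-4-(3,4-dimethoxybenzoyl)oxolan-2-one | COc1ccc(C(=O)[C@H]2COC(=O)[C@@H]2Cc2ccc(OCc3ccccc3)c(OCc3ccccc3)c2)cc1OC
F3 | step 1 | tert-butyl 4-[(4R)-4-benzyl-2-oxo-1,3-oxazolidin-3-yl]-4-oxobutanoate | CC(C)(C)OC(=O)CCC(=O)N1[C@H](Cc2ccccc2)COC1=O
F4 | step 1 | tert-butyl (3R)-3-[3,4-bis(benzyloxy)benzyl]-4-[(4R)-4-benzyl-2-oxo-1,3-oxazolidin-3-yl]-4-oxobutanoate | CC(C)(C)OC(=O)C[C@@H](Cc1ccc(OCc2ccccc2)c(OCc2ccccc2)c1)C(=O)N1[C@H](Cc2ccccc2)COC1=O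
F5 | step 1 | (2R)-2-[3,4-bis(benzyloxy)benzyl]-4-tert-butoxy-4-oxobutanoic acid | CC(C)(C)OC(=O)C[C@@H](Cc1ccc(OCc2ccccc2)c(OCc2ccccc2)c1)C(=O)O
F6 | step 1 | (2R,3RS)-2-[3,4-bis(benzyloxy)benzyl]-4-tert-butoxy-3-(hydroxymethyl)-4-oxobutanoic acid | CC(C)(C)OC(=O)C(CO)[C@@H](Cc1ccc(OCc2ccccc2)c(OCc2ccccc2)c1)C(=O)O
F7 | step 1 | (3S,4R)-4-[3,4-bis(benzyloxy)benzyl]-5-oxooxolane-3-carboxylic acid (cis) | OC(=O)[C@@H]1COC(=O)[C@@H]1Cc1ccc(OCc2ccccc2)c(OCc2ccccc2)c1
F0 | step 2 | none | none
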